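The chroman is disconnected into an arene and the intact C20 chain: the dihydropyran ring (O1, C2, C3, C4, C4a, C8a) is closed by joining C1–C3 of (2E,6E,10E)-geranylgeraniol to the phenolic oxygen O1 and the adjacent free ring carbon C4a of a methylhydroquinone monoacetate. In one operation a confined chiral Brønsted acid should effect Friedel–Crafts allylation (C4–C4a) and enantioface-selective ring-closing hydroalkoxylation of the E-alkene (O1–C2), which creates the (R)-configured quaternary C2. The step exploits the ortho relationship of O1 and C4a on the arene and the allylic C4–C3=C2 unit of the chain. Deacetylation and C5 formylation of the resulting δ-tocotrienol complete the route.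

Key step: step 2

Remark: the sense of induction of the proposed acid-catalysed ring closure cannot be assigned in advance; the enantiomer of the catalyst that favours the (2R)-chroman is the one used.

Step 1
Reactants: 1 4'-hydroxy-3'-methylacetophenone
Product: 2 4-hydroxy-3-methylphenyl acetate
Conditions: mCPBA (1.3 equiv), CH2Cl2, 0 °C to rt; aq. Na2SO3/NaHCO3 work-up
Reagents that add atoms: mCPBA (3-chloroperoxybenzoic acid), O=C(OO)c1cccc(Cl)c1
Why: Baeyer–Villiger oxidation, in which the electron-rich 4-hydroxyaryl group of the peracid adduct migrates in preference to methyl, so the acetate should be placed regiospecifically on the oxygen para to the free, methyl-flanked hydroxyl; no stereocenter is formed.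

Step 2
Reactants: 2 4-hydroxy-3-methylphenyl acetate; 3 (2E,6E,10E)-geranylgeraniol
Product: 5 (R)-δ-tocotrienol acetate, via ortho-geranylgeranyl phenol 4 (not isolated)
Conditions: IDPi acid (5 mol %, the antipode that furnishes the (2R) product; imidodiphosphorimidate of two identical 3,3'-bis[3,5-bis(trifluoromethyl)phenyl]-BINOL units, N-triflyl), 2 (1.5 equiv), 5 Å molecular sieves, cyclohexane/CHCl3 4:1, 0 °C then 40 °C
Reagents that add atoms: none
Why: Proposed new method: the strong confined acid ionises the allylic C–OH of 3 to the (2E)-allyl cation as a contact ion pair, which attacks 2 through its primary terminus at the only ring carbon ortho to the free hydroxyl (Friedel–Crafts allylation, aryl–CH2 bond, giving 4), and the same acid then protonates the proximal E-alkene of 4 at C3 (chroman numbering) while the phenol oxygen adds to C2 from the opposite face (ring-closing hydroalkoxylation, O–C2 bond). The closest known reaction types are the classical acid-mediated condensation of hydroquinone monoesters with phytol to tocopherol esters, which makes the same two bonds without control at C2, and the imidodiphosphorimidate-catalysed asymmetric intramolecular hydroalkoxylation of unactivated alkenes. The dihydropyran ring is closed in the 6-endo-trig mode, with the tertiary-cation-like C2 as acceptor. The new stereocenter C2 is controlled by the catalyst: the chiral anion pocket selects which face of the E-alkene is protonated, and because H and O add anti, the defined E geometry turns this choice into one configuration at C2. The step needs site selectivity on the arene, secured by the acetate that leaves only the position ortho to the free OH activated, and retention of the 2E geometry, secured by starting from the primary E-allylic alcohol. It also needs chemoselectivity for the proximal alkene over the three remote trisubstituted alkenes, which rests on participation of the phenol oxygen (no nucleophile is within reach of the remote alkenes) and on the non-polar, non-ionising medium.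

Step 3
Reactants: 5 (R)-δ-tocotrienol acetate
Product: 6 (R)-δ-tocotrienol
Conditions: K2CO3 (0.2 equiv), MeOH, argon, 0 °C to rt; aq. NH4Cl work-up
Reagents that add atoms: none
Why: Base-catalysed transesterification of the aryl acetate with methanol (the phenoxide is a good leaving group), which should leave the trisubstituted alkenes and the C2 ether stereocenter untouched when air is excluded.

Step 4
Reactants: 6 (R)-δ-tocotrienol
Product: 7 (R)-5-formyl-δ-tocotrienol (target)
Conditions: anhydrous MgCl2 (2 equiv), Et3N (4 equiv), paraformaldehyde (6 equiv), THF, reflux, argon; 1 M HCl work-up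
Reagents that add atoms: paraformaldehyde (formaldehyde equivalent), C=O
Why: Magnesium phenoxide-mediated ortho-formylation (Casnati–Skattebøl reaction), in which the chelated phenoxide is hydroxymethylated at an ortho carbon and the benzylic alkoxide is oxidised by hydride transfer to a second formaldehyde, attack being expected at C5 and not at C7 because the fused dihydropyran localises the higher electron density at C5 (the site of classical electrophilic substitution of 8-methylchroman-6-ols) and C7 is flanked by the C8 methyl; no stereocenter is formed and C2 is untouched.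

Compound list
1 | 4'-hydroxy-3'-methylacetophenone | CC(=O)c1ccc(O)c(C)c1 | starting material
2 | 4-hydroxy-3-methylphenyl acetate | CC(=O)Oc1ccc(O)c(C)c1 | intermediate
3 | (2E,6E,10E)-geranylgeraniol, (2E,6E,10E)-3,7,11,15-tetramethylhexadeca-2,6,10,14-tetraen-1-ol | CC(C)=CCC/C(C)=C/CC/C(C)=C/CC/C(C)=C/CO | starting material
4 | 4-hydroxy-3-methyl-5-[(2E,6E,10E)-3,7,11,15-tetramethylhexadeca-2,6,10,14-tetraen-1-yl]phenyl acetate (ortho-geranylgeranyl phenol) | CC(C)=CCC/C(C)=C/CC/C(C)=C/CC/C(C)=C/Cc1cc(OC(C)=O)cc(C)c1O | intermediate
5 | (2R)-2,8-dimethyl-2-[(3E,7E)-4,8,12-trimethyltrideca-3,7,11-trien-1-yl]-3,4-dihydro-2H-chromen-6-yl acetate ((R)-δ-tocotrienol acetate) | CC(C)=CCC/C(C)=C/CC/C(C)=C/CC[C@]1(C)CCc2cc(OC(C)=O)cc(C)c2O1 | intermediate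
6 | (2R)-2,8-dimethyl-2-[(3E,7E)-4,8,12-trimethyltrideca-3,7,11-trien-1-yl]-3,4-dihydro-2H-chromen-6-ol ((R)-δ-tocotrienol) | CC(C)=CCC/C(C)=C/CC/C(C)=C/CC[C@]1(C)CCc2cc(O)cc(C)c2O1 | intermediate
7 | (2R)-6-hydroxy-2,8-dimethyl-2-[(3E,7E)-4,8,12-trimethyltrideca-3,7,11-trien-1-yl]-3,4-dihydro-2H-chromene-5-carbaldehyde | CC(C)=CCC/C(C)=C/CC/C(C)=C/CC[C@]1(C)CCc2c(C=O)c(O)cc(C)c2O1 | target

Total step count: 4. Longest linear sequence: 4 steps (1 to 2 to 5 to 6 to 7); 3 enters in step 2.

Steps most likely to fail

Step 2 (bears the label Proposed new method). Three processes may defeat it: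
- the strong acid may protonate the three remote trisubstituted alkenes, leading to cation–olefin cyclisation or double-bond migration in the side chain;
- the 2E geometry may be lost through reversible capture of the allyl cation at its tertiary terminus;
- facial discrimination in the ring-closing protonation may be weak.

The fallback uses known chemistry, raises the oxidation level of the C3 unit and separates the two bond formations. It sets out from 2, which is iodinated at the free position ortho to the hydroxyl (N-iodosuccinimide, CH2Cl2, 0 °C) to give 4-hydroxy-3-iodo-5-methylphenyl acetate F1. A Heck reaction of F1 with commercial (6E,10E)-geranyllinalool (Pd(OAc)2, Et3N, DMF, 80 °C; only the monosubstituted vinyl group inserts) should give the (E)-styryl tertiary carbinol 4-hydroxy-3-[(1E,6E,10E)-3-hydroxy-3,7,11,15-tetramethylhexadeca-1,6,10,14-tetraen-1-yl]-5-methylphenyl acetate F2. F2 is ionised by a chiral BINOL-derived N-triflyl phosphoramide (toluene, −60 °C), an acid too weak to protonate isolated alkenes. Ring closure within the chiral contact ion pair (asymmetric intramolecular allylic substitution, known for ortho-hydroxystyryl tertiary carbinols) should give the chromene (2R)-2,8-dimethyl-2-[(3E,7E)-4,8,12-trimethyltrideca-3,7,11-trien-1-yl]-2H-chromen-6-yl acetate F3. Hydrogenation of its cis-disubstituted C3=C4 bond with H2 and RhCl(PPh3)3 (benzene, rt), which should leave the trisubstituted alkenes untouched, returns to the route at 5.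

Step 4. The magnesium-templated hydroxymethylation may discriminate poorly between the two ring carbons ortho to the phenol (C5 and C7). The fallback sets out from 6. Low-temperature electrophilic bromination (N-bromosuccinimide, 1 equiv, CH2Cl2, −78 °C) should give (2R)-5-bromo-2,8-dimethyl-2-[(3E,7E)-4,8,12-trimethyltrideca-3,7,11-trien-1-yl]-3,4-dihydro-2H-chromen-6-ol F4. This substitution is governed by ring electronics alone, and its product can be purified before the carbon is introduced. Deprotonation and bromine–lithium exchange (n-BuLi, 2.2 equiv, THF, −78 °C), then quench of the O,C-dilithio species with DMF, returns to the route at 7.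

Step 1. The peracid may oxidise the free, electron-rich phenol ring (quinone formation) in competition with oxygen insertion. The fallback sets out from 1. Silylation (TBSCl, imidazole, DMF) gives 1-[4-(tert-butyldimethylsilyloxy)-3-methylphenyl]ethanone F5. Baeyer–Villiger oxidation of this less oxidisable silyl ether (mCPBA, CH2Cl2) gives 4-(tert-butyldimethylsilyloxy)-3-methylphenyl acetate F6. Desilylation with HF·pyridine (THF, 0 °C), which should spare the aryl acetate, returns to the route at 2.

Further compounds
F1 | step 2 | 4-hydroxy-3-iodo-5-methylphenyl acetate | CC(=O)Oc1cc(C)c(O)c(I)c1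
F2 | step 2 | 4-hydroxy-3-[(1E,6E,10E)-3-hydroxy-3,7,11,15-tetramethylhexadeca-1,6,10,14-tetraen-1-yl]-5-methylphenyl acetate (racemic at the carbinol carbon) | CC(C)=CCC/C(C)=C/CC/C(C)=C/CCC(C)(O)/C=C/c1cc(OC(C)=O)cc(C)c1O
F3 | step 2 | (2R)-2,8-dimethyl-2-[(3E,7E)-4,8,12-trimethyltrideca-3,7,11-trien-1-yl]-2H-chromen-6-yl acetate | CC(C)=CCC/C(C)=C/CC/C(C)=C/CC[C@]1(C)C=Cc2cc(OC(C)=O)cc(C)c2O1
F4 | step 4 | (2R)-5-bromo-2,8-dimethyl-2-[(3E,7E)-4,8,12-trimethyltrideca-3,7,11-trien-1-yl]-3,4-dihydro-2H-chromen-6-ol | CC(C)=CCC/C(C)=C/CC/C(C)=C/CC[C@]1(C)CCc2c(Br)c(O)cc(C)c2O1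
F5 | step 1 | 1-[4-(tert-butyldimethylsilyloxy)-3-methylphenyl]ethanone | CC(=O)c1ccc(O[Si](C)(C)C(C)(C)C)c(C)c1
F6 | step 1 | 4-(tert-butyldimethylsilyloxy)-3-methylphenyl acetate | CC(=O)Oc1ccc(O[Si](C)(C)C(C)(C)C)c(C)c1
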